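**Retrosynthetic overview**
- The enone C=C is cut by a Claisen–Schmidt disconnection. This gives a ring A methyl ketone (the dihydrobenzofuran) and 2,2-dimethyl-2H-chromene-6-carbaldehyde (ring B with its pyran, made from 4-hydroxybenzaldehyde by a propargyl ether Claisen rearrangement).
- Feature used: in the dihydrofuran fused to ring A, the array ArO1–C2(H)–C(CH3)2–OH is the constitutional isomer of ArO1–C2(CH3)2–C3(H)–OH in a 3-hydroxy-2,2-dimethylchroman. Only the aryloxy oxygen and the hydroxyl have changed places on two neighbouring carbons.
- The furan is therefore made by ring contraction. The chroman C3–OH is activated, O1 attacks from the rear (1,2-aryloxy shift through an oxiranium ion), and water captures the CMe2 carbon, turning 3S into 2R.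
- The 3S carbinol comes from catalytic asymmetric epoxidation of the chromene built from 2,4-dihydroxyacetophenone and 3-methylbut-2-enal, followed by benzylic C4–O hydrogenolysis.
- Ring order: pyran on ring A, then oxirane (opened), then dihydrofuran by contraction. The pyran on ring B is made in a separate branch, and the two halves are joined last.

Key step: step 5

Assumption: the acetylated chromene is taken to follow the facial preference established for other 2,2-dimethylchromenes with an acceptor at C6, the (S,S)-ligand giving the 3S,4S-epoxide.

**Step 1**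
Reactants: 1 2,4-dihydroxyacetophenone; 2 3-methylbut-2-enal
Product: 4 1-(5-hydroxy-2,2-dimethyl-2H-chromen-6-yl)ethan-1-one, via o-quinone methide 3 (not isolated)
Conditions: pyridine, 140 °C, sealed vessel
Reagents that add atoms: none
Why: Formal [3+3] chromenylation of a resorcinol, in which aldol-type condensation of 2 at C3 (the carbon between the two oxygens) and loss of water should give 3, whose oxa-6π electrocyclisation closes the pyran on the 4-oxygen because the 2-hydroxyl is held in a hydrogen bond to the acetyl group.

**Step 2**
Reactants: 4 1-(5-hydroxy-2,2-dimethyl-2H-chromen-6-yl)ethan-1-one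
Product: 5 6-acetyl-2,2-dimethyl-2H-chromen-5-yl acetate
Conditions: Ac2O, pyridine, DMAP (cat.), CH2Cl2, 0 °C → rt
Reagents that add atoms: acetic anhydride, CC(=O)OC(C)=O
Why: DMAP-catalysed O-acylation overcomes the chelation of the phenol and masks it against the oxidant of step 3 and the triflic anhydride of step 5, while the weak amine bases cannot start a Baker–Venkataraman acyl shift.

**Step 3**
Reactants: 5 6-acetyl-2,2-dimethyl-2H-chromen-5-yl acetate
Product: 6 (3S,4S)-6-acetyl-3,4-epoxy-2,2-dimethylchroman-5-yl acetate
Conditions: (S,S)-[N,N'-bis(3,5-di-tert-butylsalicylidene)cyclohexane-1,2-diaminato]MnCl (5 mol%), mCPBA (2 equiv), N-methylmorpholine N-oxide (5 equiv), CH2Cl2, −78 °C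
Reagents that add atoms: mCPBA, O=C(OO)c1cccc(Cl)c1
Why: Jacobsen–Katsuki epoxidation, for which cis-configured, aryl-conjugated 2,2-dimethylchromenes with an acceptor at C6 are benchmark substrates: the alkene approaches the oxo complex of pentavalent manganese side-on over the diamine backbone, the (S,S)-ligand should deliver oxygen to the face that gives the 3S,4S-epoxide, and the anhydrous peracid/N-oxide protocol spares the methyl ketone (haloform cleavage) and the aryl acetate (saponification) the alkaline hypochlorite of the aqueous variant.

**Step 4**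
Reactants: 6 (3S,4S)-6-acetyl-3,4-epoxy-2,2-dimethylchroman-5-yl acetate
Product: 7 (S)-6-acetyl-3-hydroxy-2,2-dimethylchroman-5-yl acetate
Conditions: H2 (1 atm), 10% Pd/C, EtOAc, rt, stopped after one equivalent of H2
Reagents that add atoms: none
Why: Heterogeneous hydrogenolysis cleaves only the benzylic C4–O bond of the aryl oxirane, so that C4 becomes CH2 and the C3–O bond keeps its 3S configuration, and the strained benzylic epoxide should be consumed well before the aryl ketone or the acetate react.

**Step 5**
Reactants: 7 (S)-6-acetyl-3-hydroxy-2,2-dimethylchroman-5-yl acetate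
Product: 10 (R)-5-acetyl-2-(2-hydroxypropan-2-yl)-2,3-dihydrobenzofuran-4-yl acetate, via C3 triflate 8 (not isolated), via aryloxiranium ion 9 (not isolated)
Conditions: Tf2O (1.1 equiv), 2,6-di-tert-butyl-4-methylpyridine (3 equiv), CH2Cl2, −78 → −20 °C; then acetone–H2O (3:1) added at −20 °C, → 40 °C
Reagents that add atoms: water, O (the hydroxyl oxygen of 10); triflic anhydride, O=S(=O)(OS(=O)(=O)C(F)(F)F)C(F)(F)F (the triflyl group of 8 only)
Why: The C3 hydroxyl is turned into triflate 8, and in the half-chair with the triflate pseudo-equatorial the C2–O1 bond lies anti-periplanar to C3–OTf, so O1 attacks C3 from the rear as triflate leaves to give bicyclic ion 9, after which water attacks the CMe2 carbon and breaks the old O1–C2 bond, which amounts to a 1,2-aryloxy shift that contracts the pyran to the dihydrofuran. The closest known reactions are the ring contractions of activated 3-hydroxy-2,2-dimethylchromans (sulfonates, DAST adducts) to 2-(2-substituted propan-2-yl)dihydrobenzofurans and of equatorial pyranoside 2-triflates to 2,5-anhydro sugars. The new O1–C bond forms in a closure that is 3-exo-tet for the oxiranium ring and 5-exo-tet for the dihydrofuran ring that survives. The single stereocentre is controlled by the substrate: one inversion at the carbinol carbon turns 3S into 2R, and a free secondary cation, which would racemise, is avoided because ionisation is concerted with the shift. The site of opening is fixed by the gem-dimethyl group, which carries most of the positive charge of 9, and attack of water at the secondary carbon would merely return 7 by double inversion. The acetyl group para to O1 weakens its participation, hence the triflate, the ionising aqueous acetone (a nitrile solvent would intercept the cation in a Ritter reaction) and the hindered pyridine, which together hold back E2 loss of triflic acid to chromene 5, the competing methyl shift and proton loss from 9, while direct SN2 attack of water is blocked by the neopentyl-like surroundings of C3.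

**Step 6**
Reactants: 11 4-hydroxybenzaldehyde; 12 3-chloro-3-methylbut-1-yne
Product: 13 4-[(2-methylbut-3-yn-2-yl)oxy]benzaldehyde
Conditions: K2CO3, KI (cat.), CuI (cat.), acetone, reflux
Reagents that add atoms: none
Why: Copper-assisted Williamson-type O-alkylation of the phenoxide with a tertiary propargylic chloride, which runs through a copper acetylide-derived electrophile and is therefore not stopped by the tertiary centre.

**Step 7**
Reactants: 13 4-[(2-methylbut-3-yn-2-yl)oxy]benzaldehyde
Product: 16 2,2-dimethyl-2H-chromene-6-carbaldehyde, via allenylphenol 14 (not isolated), via formyl o-quinone methide 15 (not isolated)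
Conditions: N,N-diethylaniline, 190 °C
Reagents that add atoms: none
Why: Aromatic propargyl Claisen rearrangement with tautomerisation should give 14, a 1,5-hydrogen shift 15, and oxa-6π electrocyclisation the pyran on ring B, and since both ortho positions are equivalent no regiochemical question arises.

**Step 8**
Reactants: 10 (R)-5-acetyl-2-(2-hydroxypropan-2-yl)-2,3-dihydrobenzofuran-4-yl acetate; 16 2,2-dimethyl-2H-chromene-6-carbaldehyde
Product: 18 (E)-3-(2,2-dimethyl-2H-chromen-6-yl)-1-[(2R)-4-hydroxy-2-(2-hydroxypropan-2-yl)-2,3-dihydrobenzofuran-5-yl]prop-2-en-1-one (target), via phenol ketone 17 (not isolated)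
Conditions: KOH (50% aq), EtOH, 0 °C, 30 min; then 16, rt, 24–48 h; 1 M HCl to pH 5 at 0 °C
Reagents that add atoms: none
Why: Claisen–Schmidt condensation, in which hydroxide in the protic medium cleaves the aryl acetate far faster than an enolate could attack it (no Baker–Venkataraman shift), the enolate of the freed ketone 17 adds to the non-enolisable aldehyde 16 and E1cB loss of water should give the E-enone, the hydrogen-bonded 2'-hydroxyl favours the open chalcone over the flavanone, and C2 of the dihydrofuran carries no acidic hydrogen, so that 2R is kept.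

**Compound list**
1 | 2,4-dihydroxyacetophenone | CC(=O)c1ccc(O)cc1O | starting material
2 | 3-methylbut-2-enal | CC(C)=CC=O | starting material
3 | 4-acetyl-3-hydroxy-2-(3-methylbut-2-en-1-ylidene)cyclohexa-3,5-dien-1-one (o-quinone methide) | CC(=O)C1=C(O)C(=CC=C(C)C)C(=O)C=C1 | intermediate (not isolated)
4 | 1-(5-hydroxy-2,2-dimethyl-2H-chromen-6-yl)ethan-1-one | CC(=O)c1ccc2c(c1O)C=CC(C)(C)O2 | intermediate
5 | 6-acetyl-2,2-dimethyl-2H-chromen-5-yl acetate | CC(=O)Oc1c(C(C)=O)ccc2c1C=CC(C)(C)O2 | intermediate
6 | (3S,4S)-6-acetyl-3,4-epoxy-2,2-dimethylchroman-5-yl acetate [(1aS,7bS)-6-acetyl-2,2-dimethyl-1a,7b-dihydro-2H-oxireno[2,3-c]chromen-7-yl acetate] | CC(=O)Oc1c(C(C)=O)ccc2c1[C@@H]3O[C@@H]3C(C)(C)O2 | intermediate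
7 | (S)-6-acetyl-3-hydroxy-2,2-dimethylchroman-5-yl acetate | CC(=O)Oc1c(C(C)=O)ccc2c1C[C@H](O)C(C)(C)O2 | intermediate
8 | (S)-6-acetyl-2,2-dimethyl-3-(trifluoromethylsulfonyloxy)chroman-5-yl acetate | CC(=O)Oc1c(C(C)=O)ccc2c1C[C@H](OS(=O)(=O)C(F)(F)F)C(C)(C)O2 | intermediate (not isolated)
9 | bicyclic aryloxiranium ion, O1 bridging the former C3 (now R) and the CMe2 carbon, triflate as counter-ion | CC(=O)Oc1c(C(C)=O)ccc2c1C[C@H]3[O+]2C3(C)C | intermediate (not isolated)
10 | (R)-5-acetyl-2-(2-hydroxypropan-2-yl)-2,3-dihydrobenzofuran-4-yl acetate | CC(=O)Oc1c(C(C)=O)ccc2c1C[C@H](C(C)(C)O)O2 | intermediate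
11 | 4-hydroxybenzaldehyde | O=Cc1ccc(O)cc1 | starting material
12 | 3-chloro-3-methylbut-1-yne | C#CC(C)(C)Cl | starting material
13 | 4-[(2-methylbut-3-yn-2-yl)oxy]benzaldehyde | C#CC(C)(C)Oc1ccc(C=O)cc1 | intermediate
14 | 4-hydroxy-3-(3-methylbuta-1,2-dien-1-yl)benzaldehyde | CC(C)=C=Cc1cc(C=O)ccc1O | intermediate (not isolated)
15 | 3-(3-methylbut-2-en-1-ylidene)-4-oxocyclohexa-1,5-diene-1-carbaldehyde | O=CC1=CC(=CC=C(C)C)C(=O)C=C1 | intermediate (not isolated)
16 | 2,2-dimethyl-2H-chromene-6-carbaldehyde | CC1(C)C=Cc2cc(C=O)ccc2O1 | intermediate
17 | 1-[(2R)-4-hydroxy-2-(2-hydroxypropan-2-yl)-2,3-dihydrobenzofuran-5-yl]ethan-1-one | CC(=O)c1ccc2c(c1O)C[C@H](C(C)(C)O)O2 | intermediate (not isolated)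
18 | (E)-3-(2,2-dimethyl-2H-chromen-6-yl)-1-[(2R)-4-hydroxy-2-(2-hydroxypropan-2-yl)-2,3-dihydrobenzofuran-5-yl]prop-2-en-1-one | CC1(C)C=Cc2cc(/C=C/C(=O)c3ccc4c(c3O)C[C@H](C(C)(C)O)O4)ccc2O1 | target

**Step count**
Total step count: 8.
Longest linear sequence: 6 (steps 1, 2, 3, 4, 5 and 8).

**Steps most likely to fail**

Step 5. Participation of O1 may be too weak, because its lone pair is drained by the para acetyl group. Base-induced loss of triflic acid towards the benzylic C4–H could then outrun hydration, as could loss of a methyl proton from ion 9 before water arrives.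
- The fallback sets out from 7 and comes back at 10. It separates the contraction from the making of the C–OH bond.
- 7 is triflated to 8 as before, but the mixture is kept strictly anhydrous with excess hindered pyridine in 1,2-dichloroethane and warmed. Ion 9 then ends by losing a methyl proton and should give (R)-5-acetyl-2-(prop-1-en-2-yl)-2,3-dihydrobenzofuran-4-yl acetate F1.
- The tertiary alcohol is then installed by a radical route, Mukaiyama hydration (Co(acac)2 cat., PhSiH3, O2, THF, rt). This adds in the Markovnikov sense to the 1,1-disubstituted alkene without touching C2 and gives 10.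
- Any chromene 5 re-formed by elimination goes back to step 3.

Step 4. The aryl ketone may be over-reduced. Alternatively, palladium may isomerise the oxirane to the C3 ketone, and unselective reduction of that ketone would cost material or enantiopurity.
- The fallback sets out from 6 and comes back at 7. It replaces hydrogenolysis by ionic opening followed by radical dehalogenation.
- LiBr and AcOH in THF at 0 °C should open the oxirane at the benzylic carbon with inversion. The product is trans-(3R,4R)-6-acetyl-4-bromo-3-hydroxy-2,2-dimethylchroman-5-yl acetate F2. C3 is unchanged in space, and its descriptor changes only because bromine raises the rank of C4.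
- Bu3SnH with AIBN in toluene at 80 °C then removes the bromine under neutral conditions that leave ketone and acetate alone, giving 7.

Step 8. Enolisation may be slow because the ketone is present as its chelated phenoxide. The 2'-hydroxychalcone may also close by oxa-Michael addition to the flavanone during the long exposure to base.
- The fallback sets out from 10 and comes back at 18. It blocks the phenol during the condensation.
- K2CO3 in MeOH gives 17, this time isolated.
- Allyl bromide and K2CO3 in DMF at 50 °C give 1-[(2R)-4-(allyloxy)-2-(2-hydroxypropan-2-yl)-2,3-dihydrobenzofuran-5-yl]ethan-1-one F3.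
- Condensation with 16 (KOH, EtOH, rt) should now be faster and cannot end in a flavanone. It gives (E)-1-[(2R)-4-(allyloxy)-2-(2-hydroxypropan-2-yl)-2,3-dihydrobenzofuran-5-yl]-3-(2,2-dimethyl-2H-chromen-6-yl)prop-2-en-1-one F4.
- Neutral deallylation with Pd(PPh3)4 (cat.) and morpholine in THF at rt spares the chromene and the tertiary alcohol and gives 18.

**Further compounds**
F1 | step 5 | (R)-5-acetyl-2-(prop-1-en-2-yl)-2,3-dihydrobenzofuran-4-yl acetate | CC(=O)Oc1c(C(C)=O)ccc2c1C[C@H](C(C)=C)O2
F2 | step 4 | (3R,4R)-6-acetyl-4-bromo-3-hydroxy-2,2-dimethylchroman-5-yl acetate (trans) | CC(=O)Oc1c(C(C)=O)ccc2c1[C@@H](Br)[C@H](O)C(C)(C)O2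
F3 | step 8 | 1-[(2R)-4-(allyloxy)-2-(2-hydroxypropan-2-yl)-2,3-dihydrobenzofuran-5-yl]ethan-1-one | CC(=O)c1ccc2c(c1OCC=C)C[C@H](C(C)(C)O)O2
F4 | step 8 | (E)-1-[(2R)-4-(allyloxy)-2-(2-hydroxypropan-2-yl)-2,3-dihydrobenzofuran-5-yl]-3-(2,2-dimethyl-2H-chromen-6-yl)prop-2-en-1-one | CC1(C)C=Cc2cc(/C=C/C(=O)c3ccc4c(c3OCC=C)C[C@H](C(C)(C)O)O4)ccc2O1
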